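**Retrosynthetic overview**
1. The target is the (3R)-isoflavanone 16. The last step frees the 5-OH from a 5-OMe group; that methyl ether blocks the second ortho oxygen of ring A through the ring closure and so fixes its direction.
2. Ring C is closed by forming the O1–C2 bond: a catalytic enantioselective 6-endo oxa-Michael addition/protonation of a 2'-hydroxy-α-aryl vinyl ketone, which also sets C3.
3. The vinyl ketone comes from a deoxybenzoin by α-methylenation, with the phenols silylated.
4. The deoxybenzoin comes from a Houben–Hoesch union of a ring A resorcinol and a ring B arylacetonitrile. Both are made from 3-hydroxy-4,5-dimethoxybenzaldehyde: Dakin oxidation (with a temporary C-bromine block) for ring A, one-carbon homologation for ring B.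
5. Rings A and B are bought as benzene rings; ring C is the only ring formed (step 8).

Assumption: aldehyde 1 is bought as a catalogue compound, and the phosphoric acid enantiomer that gives the 3R product is chosen from the sense seen in the first run.

**Route**

Step 1
Reactants: 1 3-hydroxy-4,5-dimethoxybenzaldehyde
Product: 2 2-bromo-3-hydroxy-4,5-dimethoxybenzaldehyde
Conditions: Br2 (1.05 equiv), NaOAc, Fe powder (cat.), AcOH, 20 °C
Reagents that add atoms: bromine, BrBr
Why: Electrophilic aromatic bromination in which the free 3-OH directs bromine to C2 (ortho to OH, para to the 5-OMe, as in the bromination of isovanillin), placing a removable block on the carbon that would otherwise compete for the acyl group in step 4; the position is checked by NOE/HMBC.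

Step 2
Reactants: 2 2-bromo-3-hydroxy-4,5-dimethoxybenzaldehyde
Product: 4 2-bromo-4,5-dimethoxybenzene-1,3-diol, via aryl formate 3 (not isolated)
Conditions: mCPBA, CH2Cl2, 0 °C → rt; then MeOH, Et3N (cat.), rt
Reagents that add atoms: mCPBA (3-chloroperoxybenzoic acid), OOC(=O)c1cccc(Cl)c1
Why: Dakin-type Baeyer–Villiger oxidation, in which the electron-rich aryl group (para-OMe) migrates to oxygen and the formate is then methanolysed to the phenol.

Step 3
Reactants: 1 3-hydroxy-4,5-dimethoxybenzaldehyde
Product: 6 2-(3-hydroxy-4,5-dimethoxyphenyl)acetonitrile, via N-formyl sulfonyl enamide 5 (not isolated)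
Conditions: TosMIC, KOt-Bu (3.2 equiv), DME, −40 °C; then MeOH, 65 °C
Reagents that add atoms: TosMIC (p-toluenesulfonylmethyl isocyanide), [C-]#[N+]CS(=O)(=O)c1ccc(C)cc1
Why: Van Leusen reductive cyanation, which turns ArCHO into ArCH2CN in one operation by loss of sulfinate and formate; the extra base covers the free phenol.

Step 4
Reactants: 4 2-bromo-4,5-dimethoxybenzene-1,3-diol; 6 2-(3-hydroxy-4,5-dimethoxyphenyl)acetonitrile
Product: 8 1-(3-bromo-2,4-dihydroxy-5,6-dimethoxyphenyl)-2-(3-hydroxy-4,5-dimethoxyphenyl)ethan-1-one, via ketiminium chloride 7 (not isolated)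
Conditions: ZnCl2, HCl (g), Et2O, 0 °C; then H2O, 95 °C
Reagents that add atoms: water, O
Why: Houben–Hoesch acylation of a phloroglucinol-type ring, where the only free carbon of 4 (ortho to OH, para to OH, ortho to OMe) is the one needed, so the ketone ends up flanked by one OH and one OMe.

Step 5
Reactants: 8 1-(3-bromo-2,4-dihydroxy-5,6-dimethoxyphenyl)-2-(3-hydroxy-4,5-dimethoxyphenyl)ethan-1-one
Product: 9 1-(2,4-dihydroxy-5,6-dimethoxyphenyl)-2-(3-hydroxy-4,5-dimethoxyphenyl)ethan-1-one
Conditions: H2 (1 atm), 10% Pd/C, NaOAc, MeOH, rt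
Reagents that add atoms: none
Why: Catalytic hydrodehalogenation removes the bromine block now that it has done its job; the chelated electron-rich aryl ketone is not reduced at 1 atm.

Step 6
Reactants: 9 1-(2,4-dihydroxy-5,6-dimethoxyphenyl)-2-(3-hydroxy-4,5-dimethoxyphenyl)ethan-1-one
Product: 10 1-[2,4-bis(tert-butyldimethylsilyloxy)-5,6-dimethoxyphenyl]-2-[3-(tert-butyldimethylsilyloxy)-4,5-dimethoxyphenyl]ethan-1-one
Conditions: TBSCl (3.6 equiv), imidazole, DMF, 40 °C
Reagents that add atoms: TBSCl (tert-butyldimethylsilyl chloride), CC(C)(C)[Si](C)(C)Cl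
Why: Silyl ether formation masks all three phenols, above all the ortho-OH that would otherwise close ring C in racemic form as soon as the methylene group is put in.

Step 7
Reactants: 10 1-[2,4-bis(tert-butyldimethylsilyloxy)-5,6-dimethoxyphenyl]-2-[3-(tert-butyldimethylsilyloxy)-4,5-dimethoxyphenyl]ethan-1-one
Product: 12 1-[2,4-bis(tert-butyldimethylsilyloxy)-5,6-dimethoxyphenyl]-2-[3-(tert-butyldimethylsilyloxy)-4,5-dimethoxyphenyl]prop-2-en-1-one, via Mannich base 11 (not isolated)
Conditions: CH2(NMe2)2, Ac2O, DMF, 80 °C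
Reagents that add atoms: bis(dimethylamino)methane, CN(C)CN(C)C
Why: Mannich α-aminomethylation of the benzylic ketone by the iminium acetate formed in situ, followed by N-acetylation and elimination, gives the α-methylene ketone in one pot.

Step 8
Reactants: 12 1-[2,4-bis(tert-butyldimethylsilyloxy)-5,6-dimethoxyphenyl]-2-[3-(tert-butyldimethylsilyloxy)-4,5-dimethoxyphenyl]prop-2-en-1-one
Product: 15 (3R)-7-hydroxy-3-(3-hydroxy-4,5-dimethoxyphenyl)-5,6-dimethoxychroman-4-one, via free enone 13 (not isolated), via enol 14 (not isolated)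
Conditions: HF·pyridine, THF, 0 °C; then 3,3'-bis(2,4,6-triisopropylphenyl)-1,1'-binaphthyl-2,2'-diyl hydrogen phosphate (10 mol%, the enantiomer that delivers (3R)-15), 4 Å MS, CH2Cl2–toluene, 0 °C
Reagents that add atoms: none
Why: Proposed new method: a chiral-phosphoric-acid-catalysed 6-endo oxa-Michael addition/enantioselective protonation cascade on a 2'-hydroxy-α-aryl vinyl ketone; acidic fluoride frees the phenols without forming a phenoxide, so chelated 13 should not close on its own at 0 °C, and the phosphoric acid then bridges the phenolic OH (through P=O) and the carbonyl oxygen (through P–OH), delivering O1 to the terminal CH2 to give catalyst-bound enol 14, after which the same phosphate relays the enol proton to one face of C3 through a cyclic hydrogen-bonded transition state inside the pocket of the two triisopropylphenyl groups, so the O1–C2 bond and the C3 stereocentre (R) are made in one catalytic cycle with no achiral acid or base present; the closest known reaction types are organocatalytic oxa-Michael cycloetherifications of phenols onto enones (which set only a β-stereocentre) and chiral Brønsted-acid enantioselective protonation of enol derivatives of 2-aryl cyclic ketones (which set the α-aryl centre but form no C–O bond).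

Step 9
Reactants: 15 (3R)-7-hydroxy-3-(3-hydroxy-4,5-dimethoxyphenyl)-5,6-dimethoxychroman-4-one
Product: 16 (3R)-5,7-dihydroxy-3-(3-hydroxy-4,5-dimethoxyphenyl)-6-methoxychroman-4-one
Conditions: BCl3 (4 equiv), CH2Cl2, −78 → −10 °C; then H2O, −40 °C
Reagents that add atoms: none
Why: Chelation-controlled Lewis-acid ether cleavage, in which BCl3 bound to the C4 carbonyl cleaves only the peri 5-OMe through a six-membered boron chelate while the 6-, 4'- and 5'-OMe groups lack that assistance at low temperature, and no base is present to enolise C3.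

**Compound list**
1 | 3-hydroxy-4,5-dimethoxybenzaldehyde | COc1cc(C=O)cc(O)c1OC | starting material
2 | 2-bromo-3-hydroxy-4,5-dimethoxybenzaldehyde | COc1cc(C=O)c(Br)c(O)c1OC | intermediate
3 | 2-bromo-3-hydroxy-4,5-dimethoxyphenyl formate (not isolated) | COc1cc(OC=O)c(Br)c(O)c1OC | intermediate
4 | 2-bromo-4,5-dimethoxybenzene-1,3-diol | COc1cc(O)c(Br)c(O)c1OC | intermediate
5 | N-[2-(3-hydroxy-4,5-dimethoxyphenyl)-1-(4-methylbenzenesulfonyl)ethenyl]formamide (E/Z not assigned; not isolated) | COc1cc(C=C(NC=O)S(=O)(=O)c2ccc(C)cc2)cc(O)c1OC | intermediate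
6 | 2-(3-hydroxy-4,5-dimethoxyphenyl)acetonitrile | COc1cc(CC#N)cc(O)c1OC | intermediate
7 | 1-(3-bromo-2,4-dihydroxy-5,6-dimethoxyphenyl)-2-(3-hydroxy-4,5-dimethoxyphenyl)ethan-1-iminium chloride (not isolated) | [Cl-].[NH2+]=C(Cc1cc(O)c(OC)c(OC)c1)c1c(O)c(Br)c(O)c(OC)c1OC | intermediate
8 | 1-(3-bromo-2,4-dihydroxy-5,6-dimethoxyphenyl)-2-(3-hydroxy-4,5-dimethoxyphenyl)ethan-1-one | O=C(Cc1cc(O)c(OC)c(OC)c1)c1c(O)c(Br)c(O)c(OC)c1OC | intermediate
9 | 1-(2,4-dihydroxy-5,6-dimethoxyphenyl)-2-(3-hydroxy-4,5-dimethoxyphenyl)ethan-1-one | O=C(Cc1cc(O)c(OC)c(OC)c1)c1c(O)cc(O)c(OC)c1OC | intermediate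
10 | 1-[2,4-bis(tert-butyldimethylsilyloxy)-5,6-dimethoxyphenyl]-2-[3-(tert-butyldimethylsilyloxy)-4,5-dimethoxyphenyl]ethan-1-one | O=C(Cc1cc(O[Si](C)(C)C(C)(C)C)c(OC)c(OC)c1)c1c(O[Si](C)(C)C(C)(C)C)cc(O[Si](C)(C)C(C)(C)C)c(OC)c1OC | intermediate
11 | 1-[2,4-bis(tert-butyldimethylsilyloxy)-5,6-dimethoxyphenyl]-2-[3-(tert-butyldimethylsilyloxy)-4,5-dimethoxyphenyl]-3-(dimethylamino)propan-1-one (racemic; not isolated) | CN(C)CC(C(=O)c1c(O[Si](C)(C)C(C)(C)C)cc(O[Si](C)(C)C(C)(C)C)c(OC)c1OC)c1cc(O[Si](C)(C)C(C)(C)C)c(OC)c(OC)c1 | intermediate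
12 | 1-[2,4-bis(tert-butyldimethylsilyloxy)-5,6-dimethoxyphenyl]-2-[3-(tert-butyldimethylsilyloxy)-4,5-dimethoxyphenyl]prop-2-en-1-one | C=C(C(=O)c1c(O[Si](C)(C)C(C)(C)C)cc(O[Si](C)(C)C(C)(C)C)c(OC)c1OC)c1cc(O[Si](C)(C)C(C)(C)C)c(OC)c(OC)c1 | intermediate
13 | 1-(2,4-dihydroxy-5,6-dimethoxyphenyl)-2-(3-hydroxy-4,5-dimethoxyphenyl)prop-2-en-1-one (not isolated) | C=C(C(=O)c1c(O)cc(O)c(OC)c1OC)c1cc(O)c(OC)c(OC)c1 | intermediate
14 | 3-(3-hydroxy-4,5-dimethoxyphenyl)-5,6-dimethoxy-2H-chromene-4,7-diol (enol; not isolated) | OC1=C(c2cc(O)c(OC)c(OC)c2)COc2cc(O)c(OC)c(OC)c12 | intermediate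
15 | (3R)-7-hydroxy-3-(3-hydroxy-4,5-dimethoxyphenyl)-5,6-dimethoxychroman-4-one | COc1cc([C@@H]2COc3cc(O)c(OC)c(OC)c3C2=O)cc(O)c1OC | intermediate
16 | (3R)-5,7-dihydroxy-3-(3-hydroxy-4,5-dimethoxyphenyl)-6-methoxychroman-4-one | COc1cc([C@@H]2COc3cc(O)c(OC)c(O)c3C2=O)cc(O)c1OC | target

**Step count**
Total: 9 steps. Longest linear sequence: 8 steps (steps 1, 2, 4, 5, 6, 7, 8, 9); step 3 is a one-step side branch.

**Three steps most likely to fail**

Step 8 (the proposed new cascade). The risks are uncatalysed racemic closure of 13, a slow acid-catalysed addition, poor facial control in the proton transfer to 14, and erosion of the α-aryl centre on handling. Fallback (known chemistry, resolution instead of asymmetric catalysis), setting out from 12: treatment with Bu4NF in THF at 0 °C → rt removes the silyl groups and the phenoxide closes ring C without selectivity to give racemic 7-hydroxy-3-(3-hydroxy-4,5-dimethoxyphenyl)-5,6-dimethoxychroman-4-one F3. The racemate is separated by preparative supercritical-fluid chromatography on an amylose tris(3,5-dimethylphenylcarbamate) phase. The unwanted (3S)-7-hydroxy-3-(3-hydroxy-4,5-dimethoxyphenyl)-5,6-dimethoxychroman-4-one F4 is re-racemised with catalytic DBU in THF and returned to the separation. The fallback rejoins the route at 15.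

Step 4 (Houben–Hoesch on the brominated resorcinol). The hindered position may give the ketimine slowly, and HCl could shift or strip the blocking bromine. Fallback (Friedel–Crafts acylation with a free carboxylic acid instead of the nitrile/ketimine pathway, no HCl), setting out from 6 and 4: the nitrile 6 is hydrolysed with aqueous NaOH at reflux and acidified to give 2-(3-hydroxy-4,5-dimethoxyphenyl)acetic acid F1. F1 and 4 are then heated in BF3·OEt2 at 70 °C, and aqueous NaOAc work-up breaks the boron chelate. The fallback rejoins the route at 8.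

Step 7 (α-methylenation). The ketone is flanked by two ortho substituents, and the α-aryl vinyl ketone can dimerise or polymerise on heating. Fallback (carbonyl olefination instead of Mannich/elimination), setting out from 10: SeO2 in 1,4-dioxane at 90 °C oxidises the benzylic CH2 to give 1-[2,4-bis(tert-butyldimethylsilyloxy)-5,6-dimethoxyphenyl]-2-[3-(tert-butyldimethylsilyloxy)-4,5-dimethoxyphenyl]ethane-1,2-dione F2. One equivalent of Ph3P=CH2 (from Ph3PCH3Br and KN(SiMe3)2, THF, −78 → 0 °C) then attacks the unhindered carbonyl next to ring B, not the carbonyl shielded by the silyloxy and methoxy groups of ring A. The fallback rejoins the route at 12.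

**Further compounds**
F1 | step 4 | 2-(3-hydroxy-4,5-dimethoxyphenyl)acetic acid | COc1cc(CC(=O)O)cc(O)c1OC
F2 | step 7 | 1-[2,4-bis(tert-butyldimethylsilyloxy)-5,6-dimethoxyphenyl]-2-[3-(tert-butyldimethylsilyloxy)-4,5-dimethoxyphenyl]ethane-1,2-dione | O=C(C(=O)c1cc(O[Si](C)(C)C(C)(C)C)c(OC)c(OC)c1)c1c(O[Si](C)(C)C(C)(C)C)cc(O[Si](C)(C)C(C)(C)C)c(OC)c1OC
F3 | step 8 | racemic 7-hydroxy-3-(3-hydroxy-4,5-dimethoxyphenyl)-5,6-dimethoxychroman-4-one | COc1cc(C2COc3cc(O)c(OC)c(OC)c3C2=O)cc(O)c1OC
F4 | step 8 | (3S)-7-hydroxy-3-(3-hydroxy-4,5-dimethoxyphenyl)-5,6-dimethoxychroman-4-one | COc1cc([C@H]2COc3cc(O)c(OC)c(OC)c3C2=O)cc(O)c1OC
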